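**Retrosynthetic overview**
1. Target ⇒ cis-pentamethyl ether: BBr3 cleaves five ArOMe groups and epimerises C2 (cis → trans) in the same flask; C3 carries the stereochemical information.
2. Stilbene ⇒ Heck coupling of the C5 aryl bromide with 3,5-dimethoxystyrene.
3. Dihydrofuran ring (the only ring formed; all benzene rings are bought) ⇒ enantioselective Rh(II)-catalysed intramolecular C–H insertion of a diaryl (donor/donor) carbene into the OCH2 of a 4-methoxybenzyl ether.
4. Diazo precursor ⇒ hydrazone of a 2-(4-methoxybenzyloxy)benzophenone, made from 5-bromo-2-hydroxybenzonitrile, 4-methoxybenzyl chloride and 3,5-dimethoxyphenylmagnesium chloride.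

Assumption: Rh2(S-PTAD)4 is taken as the catalyst antipode that gives the (3S) insertion product; if the first run shows the opposite sense, Rh2(R-PTAD)4 is used and nothing else changes.

**Route**

Step 1
Reactants: 1 5-bromo-2-hydroxybenzonitrile; 2 4-methoxybenzyl chloride
Product: 3 5-bromo-2-[(4-methoxybenzyl)oxy]benzonitrile
Conditions: K2CO3, DMF, 60 °C
Reagents that add atoms: none
Why: Williamson ether synthesis, in which the phenoxide (acidified by the ortho nitrile) displaces the benzylic chloride by SN2; no stereocentre is formed.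

Step 2
Reactants: 3 5-bromo-2-[(4-methoxybenzyl)oxy]benzonitrile; 4 3,5-dimethoxyphenylmagnesium chloride (1.0 M in THF)
Product: 7 {5-bromo-2-[(4-methoxybenzyl)oxy]phenyl}(3,5-dimethoxyphenyl)methanone, via chloromagnesium ketimide 5 (not isolated), via N-H ketimine 6 (not isolated)
Conditions: THF, 0 °C → 50 °C; then 1 M aq. HCl, rt
Reagents that add atoms: water, O
Why: Grignard addition to a nitrile stops at the magnesium ketimide (no double addition), and mild acid hydrolysis of the imine gives the ketone while the aryl bromide and the PMB ether are left alone.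

Step 3
Reactants: 7 {5-bromo-2-[(4-methoxybenzyl)oxy]phenyl}(3,5-dimethoxyphenyl)methanone
Product: 8 {5-bromo-2-[(4-methoxybenzyl)oxy]phenyl}(3,5-dimethoxyphenyl)methanone hydrazone (E/Z mixture)
Conditions: N2H4·H2O (10 equiv), AcOH (cat.), EtOH, 80 °C, sealed tube
Reagents that add atoms: hydrazine, NN
Why: Acid-catalysed hydrazone condensation, with excess hydrazine suppressing azine formation; the E/Z ratio is irrelevant because both isomers give the same diazo compound.

Step 4
Reactants: 8 {5-bromo-2-[(4-methoxybenzyl)oxy]phenyl}(3,5-dimethoxyphenyl)methanone hydrazone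
Product: 10 (2R,3S)-5-bromo-3-(3,5-dimethoxyphenyl)-2-(4-methoxyphenyl)-2,3-dihydro-1-benzofuran (2,3-cis), via diaryldiazomethane 9 (not isolated)
Conditions: MnO2 (8 equiv), CH2Cl2, 0 °C, filter through Celite; then Rh2(S-PTAD)4 (1 mol%), CH2Cl2, 0 °C → rt
Reagents that add atoms: none
Why: MnO2 dehydrogenates the hydrazone to the diazo compound, and the Rh(II) donor/donor carbene undergoes intramolecular 1,5 C–H insertion into the ether-activated benzylic CH2; the chiral PTAD paddlewheel sets C3 (S) and C2 (R) together as the kinetic cis isomer.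

Step 5
Reactants: 10 (2R,3S)-5-bromo-3-(3,5-dimethoxyphenyl)-2-(4-methoxyphenyl)-2,3-dihydro-1-benzofuran; 11 3,5-dimethoxystyrene
Product: 12 (2R,3S)-3-(3,5-dimethoxyphenyl)-5-[(E)-2-(3,5-dimethoxyphenyl)ethenyl]-2-(4-methoxyphenyl)-2,3-dihydro-1-benzofuran (cis-δ-viniferin pentamethyl ether)
Conditions: Pd(OAc)2 (5 mol%), P(o-tol)3 (10 mol%), Et3N, DMF, 100 °C
Reagents that add atoms: none
Why: Mizoroki–Heck reaction (oxidative addition to ArBr, syn insertion at the terminal alkene carbon, syn β-hydride elimination) gives the E-stilbene, and the basic medium leaves both stereocentres untouched.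

Step 6
Reactants: 12 cis-δ-viniferin pentamethyl ether
Product: 14 (2S,3S)-trans-δ-viniferin, via trans-pentamethyl ether 13 (not isolated)
Conditions: BBr3 (12 equiv), CH2Cl2, −78 °C → rt; then ice/H2O
Reagents that add atoms: none
Why: BBr3 reversibly ionises the C2–O bond to a 4-methoxyphenyl-stabilised benzylic cation that recloses to the thermodynamically favoured 2,3-trans ring (C2 R → S, C3 untouched so the ee of step 4 is kept), and Lewis-acid ether cleavage then removes all five methyl groups.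

**Compound list**
1 | 5-bromo-2-hydroxybenzonitrile | N#Cc1cc(Br)ccc1O | starting material
2 | 4-methoxybenzyl chloride | COc1ccc(CCl)cc1 | starting material
3 | 5-bromo-2-[(4-methoxybenzyl)oxy]benzonitrile | COc1ccc(COc2ccc(Br)cc2C#N)cc1 | intermediate
4 | 3,5-dimethoxyphenylmagnesium chloride | COc1cc(OC)cc([Mg]Cl)c1 | starting material
5 | N-chloromagnesio ketimine of 7 (chloromagnesium ketimide) | COc1ccc(COc2ccc(Br)cc2C(=N[Mg]Cl)c2cc(OC)cc(OC)c2)cc1 | intermediate
6 | 1-{5-bromo-2-[(4-methoxybenzyl)oxy]phenyl}-1-(3,5-dimethoxyphenyl)methanimine (N-H ketimine) | COc1ccc(COc2ccc(Br)cc2C(=N)c2cc(OC)cc(OC)c2)cc1 | intermediate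
7 | {5-bromo-2-[(4-methoxybenzyl)oxy]phenyl}(3,5-dimethoxyphenyl)methanone | COc1ccc(COc2ccc(Br)cc2C(=O)c2cc(OC)cc(OC)c2)cc1 | intermediate
8 | hydrazone of 7 (E/Z mixture, C=N geometry unspecified) | COc1ccc(COc2ccc(Br)cc2C(=NN)c2cc(OC)cc(OC)c2)cc1 | intermediate
9 | 4-bromo-2-[diazo(3,5-dimethoxyphenyl)methyl]-1-[(4-methoxybenzyl)oxy]benzene | COc1ccc(COc2ccc(Br)cc2C(=[N+]=[N-])c2cc(OC)cc(OC)c2)cc1 | intermediate
10 | (2R,3S)-5-bromo-3-(3,5-dimethoxyphenyl)-2-(4-methoxyphenyl)-2,3-dihydro-1-benzofuran (cis) | COc1ccc([C@@H]2Oc3ccc(Br)cc3[C@@H]2c2cc(OC)cc(OC)c2)cc1 | intermediate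
11 | 3,5-dimethoxystyrene | C=Cc1cc(OC)cc(OC)c1 | starting material
12 | (2R,3S)-3-(3,5-dimethoxyphenyl)-5-[(E)-2-(3,5-dimethoxyphenyl)ethenyl]-2-(4-methoxyphenyl)-2,3-dihydro-1-benzofuran (cis) | COc1ccc([C@@H]2Oc3ccc(/C=C/c4cc(OC)cc(OC)c4)cc3[C@@H]2c2cc(OC)cc(OC)c2)cc1 | intermediate
13 | (2S,3S)-3-(3,5-dimethoxyphenyl)-5-[(E)-2-(3,5-dimethoxyphenyl)ethenyl]-2-(4-methoxyphenyl)-2,3-dihydro-1-benzofuran (trans) | COc1ccc([C@H]2Oc3ccc(/C=C/c4cc(OC)cc(OC)c4)cc3[C@@H]2c2cc(OC)cc(OC)c2)cc1 | intermediate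
14 | (2S,3S)-trans-δ-viniferin, 5-[(2S,3S)-5-[(E)-2-(3,5-dihydroxyphenyl)ethenyl]-2-(4-hydroxyphenyl)-2,3-dihydro-1-benzofuran-3-yl]benzene-1,3-diol | Oc1ccc([C@H]2Oc3ccc(/C=C/c4cc(O)cc(O)c4)cc3[C@@H]2c2cc(O)cc(O)c2)cc1 | target

**Totals**
Total step count: 6. Longest linear sequence: 6 steps (1 → 3 → 7 → 8 → 10 → 12 → 14); compounds 2, 4 and 11 are bought.

**Three steps most likely to fail**

Step 4 (enantioselective C–H insertion) is the main risk: azine formation, low ee, or the wrong sense of induction. The fallback avoids diazo chemistry and sets out from ketone 7. A strong non-nucleophilic base (P4-t-Bu phosphazene, toluene, 100 °C) deprotonates the benzylic OCH2, and the carbanion adds to the ketone and loses water to give 5-bromo-3-(3,5-dimethoxyphenyl)-2-(4-methoxyphenyl)-1-benzofuran F3. Ionic hydrogenation (Et3SiH, TFA, CH2Cl2, 0 °C → rt) gives racemic trans-5-bromo-3-(3,5-dimethoxyphenyl)-2-(4-methoxyphenyl)-2,3-dihydro-1-benzofuran F4; any cis isomer equilibrates to trans in the acid. Preparative chiral HPLC on an amylose phase gives (2S,3S)-5-bromo-3-(3,5-dimethoxyphenyl)-2-(4-methoxyphenyl)-2,3-dihydro-1-benzofuran F5. Heck coupling of this with 11 under the step 5 conditions comes back to the route at 13, which is then demethylated as in step 6 with no epimerisation needed.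

Step 6 (global demethylation with epimerisation) is the second risk: the electron-rich stilbene may not survive BBr3 and HBr. The fallback changes the protecting groups and the order, and sets out from bromide 10. BBr3 (CH2Cl2, −78 °C → rt) is applied to this simpler compound, giving with the same C2 epimerisation 5-[(2S,3S)-5-bromo-2-(4-hydroxyphenyl)-2,3-dihydro-1-benzofuran-3-yl]benzene-1,3-diol F6. Silylation (TBSCl, imidazole, DMF) gives its tris(tert-butyldimethylsilyl) ether F7. The coupling partner is made from commercial 3,5-dihydroxybenzaldehyde: silylation gives 3,5-bis(tert-butyldimethylsilyloxy)benzaldehyde F8, and Wittig methylenation (Ph3P=CH2, THF) gives 3,5-bis(tert-butyldimethylsilyloxy)styrene F9. Heck coupling of these two (Pd(OAc)2, P(o-tol)3, Et3N, DMF, 100 °C) gives (2S,3S)-trans-δ-viniferin pentakis(tert-butyldimethylsilyl) ether F10. Buffered fluoride (TBAF, AcOH, THF, 0 °C) then returns to the route at the target 14 without strong acid.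

Step 2 (Grignard addition to the nitrile) is the third risk: the reaction may be sluggish, or the ortho alkoxy group may be displaced. The fallback goes through the aldehyde oxidation level and sets out from nitrile 3. DIBAL-H (toluene, −78 °C, then aq. HCl) gives 5-bromo-2-[(4-methoxybenzyl)oxy]benzaldehyde F1. Addition of 4 (THF, −78 °C → 0 °C) gives racemic {5-bromo-2-[(4-methoxybenzyl)oxy]phenyl}(3,5-dimethoxyphenyl)methanol F2. Oxidation (MnO2, CH2Cl2, rt) comes back to the route at ketone 7.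

**Further compounds**
F1 | step 2 | 5-bromo-2-[(4-methoxybenzyl)oxy]benzaldehyde | COc1ccc(COc2ccc(Br)cc2C=O)cc1
F2 | step 2 | {5-bromo-2-[(4-methoxybenzyl)oxy]phenyl}(3,5-dimethoxyphenyl)methanol (racemic) | COc1ccc(COc2ccc(Br)cc2C(O)c2cc(OC)cc(OC)c2)cc1
F3 | step 4 | 5-bromo-3-(3,5-dimethoxyphenyl)-2-(4-methoxyphenyl)-1-benzofuran | COc1ccc(-c2oc3ccc(Br)cc3c2-c2cc(OC)cc(OC)c2)cc1
F4 | step 4 | racemic trans-5-bromo-3-(3,5-dimethoxyphenyl)-2-(4-methoxyphenyl)-2,3-dihydro-1-benzofuran (both enantiomers written) | COc1ccc([C@H]2Oc3ccc(Br)cc3[C@@H]2c2cc(OC)cc(OC)c2)cc1.COc1ccc([C@@H]2Oc3ccc(Br)cc3[C@H]2c2cc(OC)cc(OC)c2)cc1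
F5 | step 4 | (2S,3S)-5-bromo-3-(3,5-dimethoxyphenyl)-2-(4-methoxyphenyl)-2,3-dihydro-1-benzofuran (trans) | COc1ccc([C@H]2Oc3ccc(Br)cc3[C@@H]2c2cc(OC)cc(OC)c2)cc1
F6 | step 6 | 5-[(2S,3S)-5-bromo-2-(4-hydroxyphenyl)-2,3-dihydro-1-benzofuran-3-yl]benzene-1,3-diol (trans) | Oc1ccc([C@H]2Oc3ccc(Br)cc3[C@@H]2c2cc(O)cc(O)c2)cc1
F7 | step 6 | tris(tert-butyldimethylsilyl) ether of F6, (2S,3S) | CC(C)(C)[Si](C)(C)Oc1ccc([C@H]2Oc3ccc(Br)cc3[C@@H]2c2cc(O[Si](C)(C)C(C)(C)C)cc(O[Si](C)(C)C(C)(C)C)c2)cc1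
F8 | step 6 | 3,5-bis(tert-butyldimethylsilyloxy)benzaldehyde | CC(C)(C)[Si](C)(C)Oc1cc(C=O)cc(O[Si](C)(C)C(C)(C)C)c1
F9 | step 6 | 3,5-bis(tert-butyldimethylsilyloxy)styrene | C=Cc1cc(O[Si](C)(C)C(C)(C)C)cc(O[Si](C)(C)C(C)(C)C)c1
F10 | step 6 | (2S,3S)-trans-δ-viniferin pentakis(tert-butyldimethylsilyl) ether | CC(C)(C)[Si](C)(C)Oc1ccc([C@H]2Oc3ccc(/C=C/c4cc(O[Si](C)(C)C(C)(C)C)cc(O[Si](C)(C)C(C)(C)C)c4)cc3[C@@H]2c2cc(O[Si](C)(C)C(C)(C)C)cc(O[Si](C)(C)C(C)(C)C)c2)cc1
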